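A fraction of the charged substrate per hour is the unit of this reckoning, and the bench habit behind it is simple: replace the curve of substrate against time by a straight line through its mean.

| setting | ochre | violet | east | south | north-west |
|---|---|---|---|---|---|
| substrate | 0.10 M | 0.10 M | 0.10 M | 0.10 M | 0.10 M |
| reagent | 0.20 M | 0.35 M | 0.260 M | 0.220 M | 0.180 M |
| initiator | 1.3 mM | 1.3 mM | 1.3 mM | 1.3 mM | 1.3 mM |
| remark | run made earlier | run made earlier |  |  |  |
| time |  |  | 12 h | 12 h | 12 h |

| run | time / h | substrate / % | product / % | first chain carrier / % |
|---|---|---|---|---|
| ochre | 0.667 | 99 | 0 | 0 |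
| ochre | 1.00 | 96 | 4 | 0 |
| ochre | 2.00 | 97 | 4 | 2 |
| ochre | 3.00 | 92 | 11 | 0 |
| ochre | 5.00 | 88 | 6 | 2 |
| ochre | 8.00 | 83 | 11 | 4 |
| violet | 1.33 | 97 | 0 | 1 |
| violet | 3.00 | 89 | 10 | 1 |
| violet | 4.00 | 88 | 11 | 0 |
| violet | 6.00 | 80 | 20 | 0 |
| violet | 8.00 | 75 | 23 | 0 |

(readings scatter by 1.5 percentage points)



- which of these there is most of at the end, counted by the substrate in it, east (substrate / product / first chain carrier)
- which of these there is most of at the end, counted by the substrate in it, south (substrate / product / first chain carrier)
- which of these there is most of at the end, counted by the substrate in it, north-west (substrate / product / first chain carrier)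
- final amount of the leader among these, as a percentage of the substrate charged, in east
- final amount of the leader among these, as a percentage of the substrate charged, in south
- final amount of the leader among these, as a percentage of the substrate charged, in north-west

Mean hourly loss is the fraction of substrate gone at the last reading divided by the time of that reading. The ochre run, at [reagent] = 0.20 M, reads 0.0212 h⁻¹, and the violet run, at [reagent] = 0.35 M, reads 0.0312 h⁻¹. These two readings stand in a ratio of 1.47 against the 1.75 between the reagent charges, but each rests on one reading with a scatter of 1.5 percentage points, set against a loss of 17.0 % in the ochre run, so this ratio cannot tell a weaker dependence from plain proportion. The plainest reckoning therefore takes the mean hourly loss as proportional to [reagent], with one factor fitted to both runs together by least squares. That proportion gives east, at [reagent] = 0.260 M, a mean hourly loss of 0.0243 h⁻¹, with 0.0206 h⁻¹ for south and 0.0168 h⁻¹ for north-west.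

The border of the habit lies at the last reading, and the asked time stands 1.50 times beyond it. Stretching the line by that ratio stretches the scatter of a reading to 2.2 points. The line also assumes a steady pace, and the readings are divided on this. The ochre run goes from 0.0267 h⁻¹ before 3.00 h to 0.0180 h⁻¹ after it, while the violet run goes from 0.0300 h⁻¹ before 4.00 h to 0.0325 h⁻¹ after it. A slowing leaves more substrate than the line says, so the line's figures are the low side: 70.8 % of substrate in east, 75.3 % in south and 79.8 % in north-west. In east the remainder exceeds what is lost, so substrate leads there.

The forecast, slightly apart from this reckoning, names substrate as leader with 69 % in east, 73 % in south and 77 % in north-west, on the ground that “Substrate should remain the leader everywhere”.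

The flask gives substrate as leader in east at 74.6 %, substrate in south at 78.0 %, and substrate in north-west at 81.5 %.

    initiator → 2 initiating radical (k = 0.0890 h⁻¹)
    substrate + initiating radical → capped initiator + first chain carrier (k = 26000 M⁻¹ s⁻¹)
    reagent + first chain carrier → product + second chain carrier (k = 4.40 × 10⁵ M⁻¹ h⁻¹)
    substrate + second chain carrier → by-product + first chain carrier (k = 1.80 × 10⁶ M⁻¹ h⁻¹)
    first chain carrier → ended carrier (k = 530 h⁻¹)
    2 first chain carrier → ended chains A (k = 5.00 × 10⁷ M⁻¹ s⁻¹)
    2 second chain carrier → ended chains B (k = 9.00 × 10⁶ M⁻¹ s⁻¹)

East's mean hourly loss up to 12 h comes to 0.0211 h⁻¹, below the reckoned 0.0243 h⁻¹, and east is not at rest then, with 34.4 % of its initiator left. Ten times the time brings east's substrate to 48.0 % and its initiator to 0 %, a further 27 points of substrate at a mean of 0.00246 h⁻¹. North-west, at 0.0154 h⁻¹ up to 12 h, loses a further 19 points at a mean of 0.00179 h⁻¹.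

Readings and results were computed with made-up constants, noise included.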